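**Strategy.** Ring A of the flavone is a phloroglucinol whose oxygens at C5 (OMe), C7 (OH) and C8a (ring O1) must be told apart, with the (S)-piperidine on C6 between C5 and C7. The route builds ring A around that C6 substituent by a vinylketene–siloxyalkyne benzannulation. A triisopropylsilyl ynol ether made from N-Boc-L-pipecolic acid (C2′ stereocentre already present) is heated with 3-benzyloxycyclobutenone. This single operation makes C5–C6 and C7–C8, closes ring A at C4a–C5, and delivers O5 as free phenol, O7 as silyl ether and O8a as benzyl ether. Ring C is then added at C4a/C8a by carbonylative alkyne annulation.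

Key step: step 4

Assumption: chromone carbons carry flavone locants and piperidine atoms primed locants; the target's C2′ is (S), the same spatial arrangement as in L-pipecolic acid, so the centre is carried through without inversion.

**Step 1**
Reactants: 1 (S)-1-(tert-butoxycarbonyl)piperidine-2-carboxylic acid (N-Boc-L-pipecolic acid)
Product: 2 1-tert-butyl 2-methyl (S)-piperidine-1,2-dicarboxylate
Conditions: MeI, KHCO3, DMF, 20 °C
Reagents that add atoms: iodomethane, CI
Why: Carboxylate O-alkylation (SN2 on iodomethane) under a base too weak to remove the α-hydrogen, so C2′ is untouched.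

**Step 2**
Reactants: 2 1-tert-butyl 2-methyl (S)-piperidine-1,2-dicarboxylate
Product: 5 tert-butyl (S)-2-[(triisopropylsilyloxy)ethynyl]piperidine-1-carboxylate, via dibromo enolate 3 (not isolated), via lithium ynolate 4 (not isolated)
Conditions: CH2Br2, lithium 2,2,6,6-tetramethylpiperidide, THF, −78 °C; LiN(SiMe3)2; n-BuLi, −78 → 20 °C; iPr3SiOTf, −78 → 0 °C
Reagents that add atoms: dibromomethane, BrCBr; triisopropylsilyl trifluoromethanesulfonate, CC(C)[Si](C(C)C)(C(C)C)OS(=O)(=O)C(F)(F)F
Why: Kowalski ynolate synthesis, in which LiCHBr2 adds to the ester, enolate 3 undergoes bromine–lithium exchange and 1,2-shift of the piperidinyl carbon with retention (the enolate keeps base away from the α-stereocentre) to ynolate 4, and the bulky silyl triflate traps it on oxygen.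

**Step 3**
Reactants: 6 3-ethoxycyclobut-2-en-1-one; 7 benzyl alcohol
Product: 8 3-(benzyloxy)cyclobut-2-en-1-one
Conditions: pyridinium p-toluenesulfonate (cat.), toluene, 5 Å sieves, 50 °C
Reagents that add atoms: none
Why: Acid-catalysed alkoxy exchange of a vinylogous ester (benzyl alcohol adds at C3 of the O-protonated enone, ethanol leaves), driven by sequestering ethanol and run well below the ring-opening temperature; surplus benzyl alcohol is removed completely because it would trap the ketene in step 4.

**Step 4**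
Reactants: 5 tert-butyl (S)-2-[(triisopropylsilyloxy)ethynyl]piperidine-1-carboxylate; 8 3-(benzyloxy)cyclobut-2-en-1-one
Product: 13 tert-butyl (S)-2-[4-(benzyloxy)-2-hydroxy-6-(triisopropylsilyloxy)phenyl]piperidine-1-carboxylate, via vinylketene 9 (not isolated), via vinylcyclobutenone 10 (not isolated), via dienylketene 11 (not isolated), via cyclohexadienone 12 (not isolated)
Conditions: 8 (1.5 equiv, two portions), toluene, 80 → 110 °C, sealed vessel
Reagents that add atoms: none
Why: Thermal conrotatory 4π opening of 8 (cutting C4a–C5) gives alkoxyvinylketene 9, which adds (2+2) across the ynol ether of 5 to give 10; reversible 4π opening of 10 (cutting what was the C5–C8 bond of the four-membered ring) gives dienylketene 11, which closes to dienone 12 and enolises to phenol 13. The closest known reaction type is the Danheiser benzannulation of cyclobutenones with siloxyalkynes to resorcinol monosilyl ethers. Ring A is closed by thermally allowed disrotatory 6π electrocyclisation of 11, which re-forms C4a–C5, so that C5–C6 and C7–C8 are the net new bonds and aromatisation makes the sequence irreversible. No stereocentre is created (the sp3 ring carbon of 10 is transient), and C2′ is a carbamate-bearing spectator that is not acidic under neutral thermolysis. The step needs (2+2) regiochemistry, which the polarised ynol ether secures: its piperidine-bearing carbon (future C6) is the nucleophilic terminus and bonds to the ketene carbon (future C5), the oxygenated carbon (future C7) bonds to the ketene CH (future C8), so OH lands on C5, OTIPS on C7 and OBn on C8a. Chemoselectivity against ketene dimerisation or O-acylation of 13 is helped by portionwise addition of 8 and by the hindered position of the new phenol.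

**Step 5**
Reactants: 13 tert-butyl (S)-2-[4-(benzyloxy)-2-hydroxy-6-(triisopropylsilyloxy)phenyl]piperidine-1-carboxylate
Product: 14 tert-butyl (S)-2-[4-(benzyloxy)-2-methoxy-6-(triisopropylsilyloxy)phenyl]piperidine-1-carboxylate
Conditions: MeI, K2CO3, acetone, 50 °C
Reagents that add atoms: iodomethane, CI
Why: Williamson O-methylation of the only free phenol (C5–OH); the silyl ether is meta to the phenoxide so it cannot migrate, and anhydrous carbonate in acetone leaves the aryl OTIPS and Boc groups intact.

**Step 6**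
Reactants: 14 tert-butyl (S)-2-[4-(benzyloxy)-2-methoxy-6-(triisopropylsilyloxy)phenyl]piperidine-1-carboxylate
Product: 15 tert-butyl (S)-2-[4-hydroxy-2-methoxy-6-(triisopropylsilyloxy)phenyl]piperidine-1-carboxylate
Conditions: H2 (1 atm), 10% Pd/C, EtOAc, 20 °C
Reagents that add atoms: none
Why: Hydrogenolysis of the aryl benzyl ether over palladium metal, done before any halogen is present; Boc, OTIPS and OMe are inert and the hindered carbamate C–N bond is not cleaved at 1 atm.

**Step 7**
Reactants: 15 tert-butyl (S)-2-[4-hydroxy-2-methoxy-6-(triisopropylsilyloxy)phenyl]piperidine-1-carboxylate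
Product: 16 tert-butyl (S)-2-[4-hydroxy-3-iodo-2-methoxy-6-(triisopropylsilyloxy)phenyl]piperidine-1-carboxylate
Conditions: N-iodosuccinimide (1.0 equiv), CH2Cl2, −20 → 0 °C, dark
Reagents that add atoms: N-iodosuccinimide, O=C1CCC(=O)N1I
Why: Electrophilic iodination ortho to the free C8a–OH; C4a lies between OH and OMe, whereas C8 lies between OH and the OTIPS group, whose silicon is pushed toward C8 by the C6 substituent and screens it, so iodine should enter at C4a.

**Step 8**
Reactants: 16 tert-butyl (S)-2-[4-hydroxy-3-iodo-2-methoxy-6-(triisopropylsilyloxy)phenyl]piperidine-1-carboxylate; 17 phenylacetylene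
Product: 19 tert-butyl (S)-2-[5-methoxy-4-oxo-2-phenyl-7-(triisopropylsilyloxy)-4H-chromen-6-yl]piperidine-1-carboxylate, via ynone 18 (not isolated)
Conditions: PdCl2(PPh3)2 (5 mol %), CO (1 atm), Et2NH, 50 °C
Reagents that add atoms: carbon monoxide, [C-]#[O+]
Why: Carbonylative Sonogashira-type annulation of an o-iodophenol, in which zerovalent palladium formed in situ inserts into C4a–I, CO insertion and alkynylation give ynone 18, and the secondary amine steers its 6-endo-dig oxa-Michael closure to ring C in preference to the 5-exo aurone.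

**Step 9**
Reactants: 19 tert-butyl (S)-2-[5-methoxy-4-oxo-2-phenyl-7-(triisopropylsilyloxy)-4H-chromen-6-yl]piperidine-1-carboxylate
Product: 21 (S)-5-methoxy-6-(1-methylpiperidin-2-yl)-2-phenyl-7-(triisopropylsilyloxy)-4H-chromen-4-one, via secondary amine 20 (not isolated)
Conditions: TFA, anisole, CH2Cl2, 0 °C; evaporate; 37% aq. HCHO, NaBH(OAc)3, MeCN, 20 °C; NaHCO3 work-up
Reagents that add atoms: formaldehyde, C=O
Why: Acidolysis of the Boc group followed by reductive amination with formaldehyde, neither of which touches the chromone; the C4 carbonyl and the flanking OTIPS deactivate ring A toward cation capture and toward ionisation of the benzylic C–N bond, so C2′ keeps its configuration.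

**Step 10**
Reactants: 21 (S)-5-methoxy-6-(1-methylpiperidin-2-yl)-2-phenyl-7-(triisopropylsilyloxy)-4H-chromen-4-one
Product: 22 (S)-7-hydroxy-5-methoxy-6-(1-methylpiperidin-2-yl)-2-phenyl-4H-chromen-4-one
Conditions: Bu4NF, AcOH, THF, 0 °C
Reagents that add atoms: none
Why: Fluoride-induced cleavage of the aryl silyl ether (strong Si–F bond), buffered and cold so that the aminophenol is not exposed to base or heat that could open the benzylic C–N bond.

**Compound list**

1 | (S)-1-(tert-butoxycarbonyl)piperidine-2-carboxylic acid (N-Boc-L-pipecolic acid) | OC(=O)[C@@H]1CCCCN1C(=O)OC(C)(C)C | starting material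
2 | 1-tert-butyl 2-methyl (S)-piperidine-1,2-dicarboxylate | COC(=O)[C@@H]1CCCCN1C(=O)OC(C)(C)C | intermediate
3 | lithium enolate of tert-butyl (S)-2-(2,2-dibromoacetyl)piperidine-1-carboxylate (not isolated) | [Li+].[O-]C(=C(Br)Br)[C@@H]1CCCCN1C(=O)OC(C)(C)C | intermediate
4 | lithium 2-[(S)-1-(tert-butoxycarbonyl)piperidin-2-yl]ethynolate (not isolated) | [Li+].[O-]C#C[C@@H]1CCCCN1C(=O)OC(C)(C)C | intermediate
5 | tert-butyl (S)-2-[(triisopropylsilyloxy)ethynyl]piperidine-1-carboxylate | CC(C)[Si](C(C)C)(C(C)C)OC#C[C@@H]1CCCCN1C(=O)OC(C)(C)C | intermediate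
6 | 3-ethoxycyclobut-2-en-1-one | CCOC1=CC(=O)C1 | starting material
7 | benzyl alcohol | OCc1ccccc1 | starting material
8 | 3-(benzyloxy)cyclobut-2-en-1-one | O=C1C=C(OCc2ccccc2)C1 | intermediate
9 | 3-(benzyloxy)buta-1,3-dien-1-one (vinylketene, not isolated) | C=C(OCc1ccccc1)C=C=O | intermediate
10 | tert-butyl (2S)-2-{3-[1-(benzyloxy)ethenyl]-4-oxo-2-(triisopropylsilyloxy)cyclobut-1-en-1-yl}piperidine-1-carboxylate (ring CH of either configuration, not isolated) | O=C1C([C@@H]2CCCCN2C(=O)OC(C)(C)C)=C(O[Si](C(C)C)(C(C)C)C(C)C)C1C(=C)OCc1ccccc1 | intermediate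
11 | tert-butyl (2S)-2-[(3E)-5-(benzyloxy)-1-oxo-3-(triisopropylsilyloxy)hexa-1,3,5-trien-2-yl]piperidine-1-carboxylate (dienylketene with ketene and enol ether termini cis, not isolated) | O=C=C([C@@H]1CCCCN1C(=O)OC(C)(C)C)/C(O[Si](C(C)C)(C(C)C)C(C)C)=C\C(=C)OCc1ccccc1 | intermediate
12 | tert-butyl (2S)-2-[4-(benzyloxy)-6-oxo-2-(triisopropylsilyloxy)cyclohexa-1,3-dien-1-yl]piperidine-1-carboxylate (not isolated) | O=C1CC(OCc2ccccc2)=CC(O[Si](C(C)C)(C(C)C)C(C)C)=C1[C@@H]1CCCCN1C(=O)OC(C)(C)C | intermediate
13 | tert-butyl (S)-2-[4-(benzyloxy)-2-hydroxy-6-(triisopropylsilyloxy)phenyl]piperidine-1-carboxylate | Oc1cc(OCc2ccccc2)cc(O[Si](C(C)C)(C(C)C)C(C)C)c1[C@@H]1CCCCN1C(=O)OC(C)(C)C | intermediate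
14 | tert-butyl (S)-2-[4-(benzyloxy)-2-methoxy-6-(triisopropylsilyloxy)phenyl]piperidine-1-carboxylate | COc1cc(OCc2ccccc2)cc(O[Si](C(C)C)(C(C)C)C(C)C)c1[C@@H]1CCCCN1C(=O)OC(C)(C)C | intermediate
15 | tert-butyl (S)-2-[4-hydroxy-2-methoxy-6-(triisopropylsilyloxy)phenyl]piperidine-1-carboxylate | COc1cc(O)cc(O[Si](C(C)C)(C(C)C)C(C)C)c1[C@@H]1CCCCN1C(=O)OC(C)(C)C | intermediate
16 | tert-butyl (S)-2-[4-hydroxy-3-iodo-2-methoxy-6-(triisopropylsilyloxy)phenyl]piperidine-1-carboxylate | COc1c(I)c(O)cc(O[Si](C(C)C)(C(C)C)C(C)C)c1[C@@H]1CCCCN1C(=O)OC(C)(C)C | intermediate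
17 | phenylacetylene | C#Cc1ccccc1 | starting material
18 | tert-butyl (S)-2-[4-hydroxy-2-methoxy-3-(3-phenylprop-2-ynoyl)-6-(triisopropylsilyloxy)phenyl]piperidine-1-carboxylate (not isolated) | COc1c(C(=O)C#Cc2ccccc2)c(O)cc(O[Si](C(C)C)(C(C)C)C(C)C)c1[C@@H]1CCCCN1C(=O)OC(C)(C)C | intermediate
19 | tert-butyl (S)-2-[5-methoxy-4-oxo-2-phenyl-7-(triisopropylsilyloxy)-4H-chromen-6-yl]piperidine-1-carboxylate | COc1c([C@@H]2CCCCN2C(=O)OC(C)(C)C)c(O[Si](C(C)C)(C(C)C)C(C)C)cc2oc(-c3ccccc3)cc(=O)c12 | intermediate
20 | (S)-5-methoxy-2-phenyl-6-(piperidin-2-yl)-7-(triisopropylsilyloxy)-4H-chromen-4-one (present as its trifluoroacetate salt, not isolated) | COc1c([C@@H]2CCCCN2)c(O[Si](C(C)C)(C(C)C)C(C)C)cc2oc(-c3ccccc3)cc(=O)c12 | intermediate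
21 | (S)-5-methoxy-6-(1-methylpiperidin-2-yl)-2-phenyl-7-(triisopropylsilyloxy)-4H-chromen-4-one | COc1c([C@@H]2CCCCN2C)c(O[Si](C(C)C)(C(C)C)C(C)C)cc2oc(-c3ccccc3)cc(=O)c12 | intermediate
22 | (S)-7-hydroxy-5-methoxy-6-(1-methylpiperidin-2-yl)-2-phenyl-4H-chromen-4-one (CNP0075577.1) | COc1c([C@@H]2CCCCN2C)c(O)cc2oc(-c3ccccc3)cc(=O)c12 | target

**Total step count:** 10.
**Longest linear sequence:** 9 steps (steps 1, 2, 4, 5, 6, 7, 8, 9, 10 from compound 1; step 3 lies on the branch that supplies 8).

**Steps most likely to fail**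

1. Step 4. What may go wrong: the vinylogous-ester cyclobutenone may resist ring opening until temperatures at which the siloxyalkyne rearranges by 1,3-silyl shift, or the alkoxyvinylketene may be lost to dimerisation or to acylation of the product phenol before the alkyne captures it. Fallback, setting out from 5 and 7 and coming back at 13: the same vinylketene 9 is generated near room temperature by 1,4-dehydrochlorination instead of electrocyclic opening. Trimethylphosphine-catalysed addition of 7 to methyl but-2-ynoate gives methyl (E)-3-(benzyloxy)but-2-enoate F1, LiOH saponification gives (E)-3-(benzyloxy)but-2-enoic acid F2, and oxalyl chloride gives (E)-3-(benzyloxy)but-2-enoyl chloride F3. Slow addition of F3 to a CH2Cl2 solution of 5 and Et3N keeps 9 at low stationary concentration, where 5 intercepts it to give vinylcyclobutenone 10. Brief warming in toluene at 80 °C then carries 10 through 11 and 12 to 13.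

2. Step 7. What may go wrong: insufficient discrimination between C4a and C8, or double iodination, which would put ring C on the wrong side of ring A. Fallback, setting out from 13 and coming back at 19: the carbon at C4a is introduced while the C5–OH is still free, by a reaction that can only occur ortho to it. Casnati–Skattebøl formylation (MgCl2, Et3N, paraformaldehyde, MeCN, reflux) gives tert-butyl (S)-2-[4-(benzyloxy)-3-formyl-2-hydroxy-6-(triisopropylsilyloxy)phenyl]piperidine-1-carboxylate F4, since C6 is blocked and only C4a is ortho. Methylation with MeI and Ag2O (non-basic, to spare the now carbonyl-activated OTIPS) gives tert-butyl (S)-2-[4-(benzyloxy)-3-formyl-2-methoxy-6-(triisopropylsilyloxy)phenyl]piperidine-1-carboxylate F5. Hydrogenolysis (H2, 10% Pd/C, EtOAc) gives tert-butyl (S)-2-[3-formyl-4-hydroxy-2-methoxy-6-(triisopropylsilyloxy)phenyl]piperidine-1-carboxylate F6. Excess lithium phenylacetylide (from 17 and n-BuLi, THF, −78 °C) gives tert-butyl (2S)-2-[4-hydroxy-3-(1-hydroxy-3-phenylprop-2-yn-1-yl)-2-methoxy-6-(triisopropylsilyloxy)phenyl]piperidine-1-carboxylate F7. MnO2 in CH2Cl2 oxidises F7 to ynone 18, and Et2NH closes it to 19. This detour also bypasses step 8, should direct alkynylation outrun carbonylation there.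

3. Step 2. What may go wrong: attack of excess alkyllithium on the carbamate, or deprotonation next to nitrogen during the warm-up that the carbenoid rearrangement needs, with loss of material or of configurational purity. Fallback, setting out from 2 and coming back at 5: the ynolate is reached by oxidation of a terminal alkyne instead of by rearrangement. Reduction of 2 with iBu2AlH (toluene, −78 °C) gives tert-butyl (S)-2-formylpiperidine-1-carboxylate F8. Ohira–Bestmann homologation (dimethyl (1-diazo-2-oxopropyl)phosphonate, K2CO3, MeOH, 0 °C) gives tert-butyl (S)-2-ethynylpiperidine-1-carboxylate F9. Deprotonation of F9 with LiN(SiMe3)2 and oxidation with LiOOtBu (THF, −78 → 0 °C) gives ynolate 4, which iPr3SiOTf silylates on oxygen to 5.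

**Further compounds**

F1 | step 4 | methyl (E)-3-(benzyloxy)but-2-enoate | COC(=O)/C=C(\C)OCc1ccccc1
F2 | step 4 | (E)-3-(benzyloxy)but-2-enoic acid | OC(=O)/C=C(\C)OCc1ccccc1
F3 | step 4 | (E)-3-(benzyloxy)but-2-enoyl chloride | ClC(=O)/C=C(\C)OCc1ccccc1
F4 | step 7 | tert-butyl (S)-2-[4-(benzyloxy)-3-formyl-2-hydroxy-6-(triisopropylsilyloxy)phenyl]piperidine-1-carboxylate | Oc1c(C=O)c(OCc2ccccc2)cc(O[Si](C(C)C)(C(C)C)C(C)C)c1[C@@H]1CCCCN1C(=O)OC(C)(C)C
F5 | step 7 | tert-butyl (S)-2-[4-(benzyloxy)-3-formyl-2-methoxy-6-(triisopropylsilyloxy)phenyl]piperidine-1-carboxylate | COc1c(C=O)c(OCc2ccccc2)cc(O[Si](C(C)C)(C(C)C)C(C)C)c1[C@@H]1CCCCN1C(=O)OC(C)(C)C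
F6 | step 7 | tert-butyl (S)-2-[3-formyl-4-hydroxy-2-methoxy-6-(triisopropylsilyloxy)phenyl]piperidine-1-carboxylate | COc1c(C=O)c(O)cc(O[Si](C(C)C)(C(C)C)C(C)C)c1[C@@H]1CCCCN1C(=O)OC(C)(C)C
F7 | step 7 | tert-butyl (2S)-2-[4-hydroxy-3-(1-hydroxy-3-phenylprop-2-yn-1-yl)-2-methoxy-6-(triisopropylsilyloxy)phenyl]piperidine-1-carboxylate (both carbinol epimers) | COc1c(C(O)C#Cc2ccccc2)c(O)cc(O[Si](C(C)C)(C(C)C)C(C)C)c1[C@@H]1CCCCN1C(=O)OC(C)(C)C
F8 | step 2 | tert-butyl (S)-2-formylpiperidine-1-carboxylate | O=C[C@@H]1CCCCN1C(=O)OC(C)(C)C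
F9 | step 2 | tert-butyl (S)-2-ethynylpiperidine-1-carboxylate | C#C[C@@H]1CCCCN1C(=O)OC(C)(C)C
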